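The target is an achiral, twofold-symmetric triaryl diether whose central ring is a hydroquinone: hydroxyl oxygens on C1 and C4, aryloxy groups on C2 and C5, bromine on C3 and C6. The route rests on swapping the C1–O and C4–O bonds for C1–CHO and C4–CHO. Formyl groups at these carbons lie ortho to C2 and C5 and so permit fluoride displacement by the outer phenol; a twofold Baeyer–Villiger (Dakin-type) oxidation then turns both ring–CHO bonds into ring–O bonds in one operation. Its precursor is 2,5-bis(2,3,5-tribromo-4-methoxyphenoxy)terephthalaldehyde; formate cleavage, bromination at C3/C6 and O-demethylation complete the synthesis.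

Key step: step 4

Remark on the chemistry: the target has no stereocentre and no configurationally stable axis is expected, so it is a single achiral compound and no enantiomer has to be selected.

Step 1
Reactants: 1 1,3-dibromo-2-methoxybenzene (2,6-dibromoanisole)
Product: 3 3,5-dibromo-4-methoxyphenol, via arylboronic pinacol ester 2 (not isolated)
Conditions: [Ir(OMe)(cod)]2 (1.5 mol%), dtbpy (3 mol%), HBpin (1.5 equiv), THF, 60 °C; then Oxone, acetone–H2O, 0 °C→rt
Reagents that add atoms: pinacolborane, CC1(C)OBOC1(C)C; Oxone (potassium peroxymonosulfate), [K+].[O-]S(=O)(=O)OO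
Why: Iridium-catalysed C–H borylation is sterically governed, so only C5–H of 1 (the one C–H without an ortho bromine, para to OMe) should react while the C–Br bonds are tolerated, and oxidation of the aryl–boron bond (1,2-aryl shift from boron to oxygen) should then give the phenol in the same flask.

Step 2
Reactants: 3 3,5-dibromo-4-methoxyphenol
Product: 4 2,3,5-tribromo-4-methoxyphenol
Conditions: NBS (1.0 equiv), pTsOH·H2O (10 mol%), MeCN, 0 °C→rt
Reagents that add atoms: N-bromosuccinimide, O=C1CCC(=O)N1Br
Why: Electrophilic aromatic bromination directed ortho by the free OH (para is blocked by OMe, the two ortho sites are equivalent); one equivalent of reagent under acidic, non-ionising conditions should stop at the monobromide, since the third bromine deactivates and crowds the ring.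

Step 3
Reactants: 4 2,3,5-tribromo-4-methoxyphenol (2.2 equiv); 5 2,5-difluoroterephthalaldehyde
Product: 7 2,5-bis(2,3,5-tribromo-4-methoxyphenoxy)terephthalaldehyde, via monofluoro monoaryloxy dialdehyde 6 (not isolated)
Conditions: K2CO3 (3 equiv), dry DMF, 100 °C, N2
Reagents that add atoms: none
Why: Twofold nucleophilic aromatic substitution (SNAr): each C–F is ortho to a formyl group that stabilises the Meisenheimer adduct, fluoride is the best leaving group for this mechanism, the acidic phenol is fully ionised by carbonate, and the non-enolisable aldehydes and unactivated aryl bromides should be untouched under dry conditions.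

Step 4
Reactants: 7 2,5-bis(2,3,5-tribromo-4-methoxyphenoxy)terephthalaldehyde
Product: 9 2,5-bis(2,3,5-tribromo-4-methoxyphenoxy)-1,4-phenylene diformate, via monoformate monoaldehyde 8 (not isolated)
Conditions: mCPBA (dried, 4 equiv), CH2Cl2, 0 °C→40 °C
Reagents that add atoms: mCPBA (3-chloroperoxybenzoic acid), OOC(=O)c1cccc(Cl)c1
Why: Baeyer–Villiger oxidation of an aryl aldehyde (Dakin-type): the peracid adds to each formyl carbon to give a Criegee adduct, and the central-ring carbon (C1, then C4) migrates from carbon to the peroxide oxygen with loss of 3-chlorobenzoate, leaving an aryl formate. The closest known reaction type is the mCPBA conversion of 2-alkoxy- and 2-aryloxybenzaldehydes into aryl formates, a standard entry to hydroxylated diaryl ethers. No ring is closed and no stereocentre is formed. The selectivity needed is aryl over hydride migration (formate, not carboxylic acid); the lone pair of the ether oxygen on the neighbouring ring carbon (C2/C5) secures it by stabilising the positive charge that builds up on the migrating carbon. The first oxidation should be the slower one because the second formyl group is para to the migrating carbon; once that group has become a formyloxy group the ring is richer and the second migration is easier, so excess peracid and gentle heating should carry monoformate 8 through to 9. The tribrominated outer rings are too electron-poor to be attacked, and anhydrous, unbuffered conditions keep the formates intact so that no free hydroquinone meets the oxidant.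

Step 5
Reactants: 9 2,5-bis(2,3,5-tribromo-4-methoxyphenoxy)-1,4-phenylene diformate
Product: 11 2,5-bis(2,3,5-tribromo-4-methoxyphenoxy)benzene-1,4-diol, via hydroxyaryl monoformate 10 (not isolated)
Conditions: HCl (cat., 1.25 M in MeOH), MeOH–THF, rt, Ar
Reagents that add atoms: none
Why: Acid-catalysed transesterification (methanolysis) of the very labile aryl formates should release the hydroquinone, and the acidic, oxygen-free medium avoids aerobic oxidation of a phenoxide to the quinone.

Step 6
Reactants: 11 2,5-bis(2,3,5-tribromo-4-methoxyphenoxy)benzene-1,4-diol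
Product: 13 3,6-dibromo-2,5-bis(2,3,5-tribromo-4-methoxyphenoxy)benzene-1,4-diol, via monobromohydroquinone 12 (not isolated)
Conditions: Br2 (2.2 equiv), AcOH–CH2Cl2, 0 °C→rt; aq. Na2S2O4 work-up
Reagents that add atoms: bromine, BrBr
Why: Electrophilic aromatic bromination of a hydroquinone: the only two free positions of the central ring (C3, C6) are each ortho to a hydroxyl and to an ether oxygen and are far more reactive than the single C–H of each tribrominated outer ring, and the dithionite wash should return any quinone formed by over-oxidation to the hydroquinone level.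

Step 7
Reactants: 13 3,6-dibromo-2,5-bis(2,3,5-tribromo-4-methoxyphenoxy)benzene-1,4-diol
Product: 15 3,6-dibromo-2,5-bis(2,3,5-tribromo-4-hydroxyphenoxy)benzene-1,4-diol (target), via monomethyl ether 14 (not isolated)
Conditions: BBr3 (8 equiv), CH2Cl2, −78 °C→rt; H2O quench, Ar
Reagents that add atoms: none
Why: Lewis-acid ether cleavage: boron coordinates each methoxy oxygen and bromide attacks the methyl carbon (SN2), whereas the diaryl ether C–O bonds offer no sp3 carbon and the aryl bromides are inert; the free hydroxyls only consume reagent as aryl borates that hydrolyse on quench.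

Compound list
1 | 1,3-dibromo-2-methoxybenzene (2,6-dibromoanisole) | COc1c(Br)cccc1Br | starting material
2 | 2-(3,5-dibromo-4-methoxyphenyl)-4,4,5,5-tetramethyl-1,3,2-dioxaborolane | COc1c(Br)cc(cc1Br)B1OC(C)(C)C(C)(C)O1 | intermediate (not isolated)
3 | 3,5-dibromo-4-methoxyphenol | COc1c(Br)cc(O)cc1Br | intermediate
4 | 2,3,5-tribromo-4-methoxyphenol | COc1c(Br)cc(O)c(Br)c1Br | intermediate
5 | 2,5-difluoroterephthalaldehyde | O=Cc1cc(F)c(C=O)cc1F | starting material
6 | 2-fluoro-5-(2,3,5-tribromo-4-methoxyphenoxy)terephthalaldehyde | O=Cc1cc(Oc2cc(Br)c(OC)c(Br)c2Br)c(C=O)cc1F | intermediate (not isolated)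
7 | 2,5-bis(2,3,5-tribromo-4-methoxyphenoxy)terephthalaldehyde | O=Cc1cc(Oc2cc(Br)c(OC)c(Br)c2Br)c(C=O)cc1Oc1cc(Br)c(OC)c(Br)c1Br | intermediate (key-step precursor)
8 | 4-formyl-2,5-bis(2,3,5-tribromo-4-methoxyphenoxy)phenyl formate | O=COc1cc(Oc2cc(Br)c(OC)c(Br)c2Br)c(C=O)cc1Oc1cc(Br)c(OC)c(Br)c1Br | intermediate (not isolated)
9 | 2,5-bis(2,3,5-tribromo-4-methoxyphenoxy)-1,4-phenylene diformate | O=COc1cc(Oc2cc(Br)c(OC)c(Br)c2Br)c(OC=O)cc1Oc1cc(Br)c(OC)c(Br)c1Br | intermediate (key-step product)
10 | 4-hydroxy-2,5-bis(2,3,5-tribromo-4-methoxyphenoxy)phenyl formate | Oc1cc(Oc2cc(Br)c(OC)c(Br)c2Br)c(OC=O)cc1Oc1cc(Br)c(OC)c(Br)c1Br | intermediate (not isolated)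
11 | 2,5-bis(2,3,5-tribromo-4-methoxyphenoxy)benzene-1,4-diol | Oc1cc(Oc2cc(Br)c(OC)c(Br)c2Br)c(O)cc1Oc1cc(Br)c(OC)c(Br)c1Br | intermediate
12 | 3-bromo-2,5-bis(2,3,5-tribromo-4-methoxyphenoxy)benzene-1,4-diol | Oc1cc(Oc2cc(Br)c(OC)c(Br)c2Br)c(O)c(Br)c1Oc1cc(Br)c(OC)c(Br)c1Br | intermediate (not isolated)
13 | 3,6-dibromo-2,5-bis(2,3,5-tribromo-4-methoxyphenoxy)benzene-1,4-diol | Oc1c(Br)c(Oc2cc(Br)c(OC)c(Br)c2Br)c(O)c(Br)c1Oc1cc(Br)c(OC)c(Br)c1Br | intermediate
14 | 3,6-dibromo-2-(2,3,5-tribromo-4-hydroxyphenoxy)-5-(2,3,5-tribromo-4-methoxyphenoxy)benzene-1,4-diol (boron-bound in the flask, drawn as the free phenol) | Oc1c(Br)c(Oc2cc(Br)c(O)c(Br)c2Br)c(O)c(Br)c1Oc1cc(Br)c(OC)c(Br)c1Br | intermediate (not isolated)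
15 | 3,6-dibromo-2,5-bis(2,3,5-tribromo-4-hydroxyphenoxy)benzene-1,4-diol | Oc1c(Br)cc(Oc2c(O)c(Br)c(Oc3cc(Br)c(O)c(Br)c3Br)c(O)c2Br)c(Br)c1Br | target

Total step count: 7. Longest linear sequence: 7 steps (1 → 3 → 4 → 7 → 9 → 11 → 13 → 15); compound 5 is purchased.

Steps most likely to fail

1. Step 4 (key step). In the Criegee adduct of the first aldehyde, hydride migration may compete with migration of the ring carbon, because the second formyl group still withdraws electron density. This would divert material to carboxylic acids, or the sequence may stall after one oxidation. The fallback sets out from phenol 4 and builds the central ring at the quinone oxidation level. Two equivalents of 4 with tetrabromo-1,4-benzoquinone (bromanil, O=C1C(Br)=C(Br)C(=O)C(Br)=C1Br) and K2CO3 in MeCN at rt should undergo twofold addition–elimination at the 2- and 5-positions, the usual outcome for tetrahaloquinones and phenoxides. This should give 2,5-dibromo-3,6-bis(2,3,5-tribromo-4-methoxyphenoxy)-1,4-benzoquinone F1. Reduction with aqueous Na2S2O4 in THF comes back to the route at compound 13, which already carries both central bromines, so only step 7 remains.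

2. Step 3. The second fluoride displacement may stall, because the first aryloxy group donates into the carbon para to it and the phenoxide of 4 is hindered and weakly nucleophilic. The aldehydes may also degrade at the temperature then required. The fallback sets out from 4 and 2,5-difluoroterephthalonitrile (N#Cc1cc(F)c(C#N)cc1F), whose cyano groups activate more strongly and tolerate hot carbonate. The same twofold SNAr (K2CO3, DMF, 80 °C) should give 2,5-bis(2,3,5-tribromo-4-methoxyphenoxy)terephthalonitrile F2. DIBAL-H (CH2Cl2, −78 °C) followed by aqueous HCl hydrolysis of the bis-aldimine comes back to the route at compound 7.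

3. Step 6. Bromine may act as an oxidant and not as an electrophile, taking the hydroquinone to the quinone, where bromide can attack the aryloxy-bearing carbons and expel the outer phenol. The fallback sets out from 11 and caps both hydroxyls (MeI, K2CO3, acetone, reflux) to give 1,4-dimethoxy-2,5-bis(2,3,5-tribromo-4-methoxyphenoxy)benzene F3, which bromine no longer oxidises to a quinone. Br2 in AcOH should then substitute the two remaining central positions to give 1,4-dibromo-2,5-dimethoxy-3,6-bis(2,3,5-tribromo-4-methoxyphenoxy)benzene F4. Treatment with BBr3 as in step 7, with more reagent, should remove all four methyl groups and come back to the route at compound 15.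

Further compounds
F1 | step 4 | 2,5-dibromo-3,6-bis(2,3,5-tribromo-4-methoxyphenoxy)cyclohexa-2,5-diene-1,4-dione | O=C1C(Br)=C(Oc2cc(Br)c(OC)c(Br)c2Br)C(=O)C(Br)=C1Oc1cc(Br)c(OC)c(Br)c1Br
F2 | step 3 | 2,5-bis(2,3,5-tribromo-4-methoxyphenoxy)benzene-1,4-dicarbonitrile | N#Cc1cc(Oc2cc(Br)c(OC)c(Br)c2Br)c(C#N)cc1Oc1cc(Br)c(OC)c(Br)c1Br
F3 | step 6 | 1,4-dimethoxy-2,5-bis(2,3,5-tribromo-4-methoxyphenoxy)benzene | COc1cc(Oc2cc(Br)c(OC)c(Br)c2Br)c(OC)cc1Oc1cc(Br)c(OC)c(Br)c1Br
F4 | step 6 | 1,4-dibromo-2,5-dimethoxy-3,6-bis(2,3,5-tribromo-4-methoxyphenoxy)benzene | COc1c(Br)c(Oc2cc(Br)c(OC)c(Br)c2Br)c(OC)c(Br)c1Oc1cc(Br)c(OC)c(Br)c1Br
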